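The side chain (C1'–C13', numbered from C2 of the chroman) is cut at C6'–C7', the CH2–CH= bond that links the homoallylic methylene of the C3'=C4' alkene to the vinylic carbon of the C7'=C8' alkene. Because the C5'–C6' unit adjoins C4', it is carried as the vinyl end of an (E)-1,3-diene on the finished, MOM-protected chroman, whose C2 stereocentre in ring B comes from (S)-linalool. In one pot 9-BBN hydroborates that vinyl end at C6' and the homoallylborane is cross-coupled with (E)-1-iodo-2,6-dimethylhepta-1,5-diene, uniting a C18 and a C9 fragment and completing the all-E triene; only MOM removal follows.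

Key step: step 10

Remarks on the chemistry: ring A is the benzene ring and ring B the dihydropyran ring of the chroman (O1, C2, C3, C4, C4a, C5–C8, C8a). (S)-(+)-Linalool of high enantiomeric purity is assumed to be purchased; it is the only source of the C2 configuration, and no later step makes or breaks a bond at that carbon.

Step 1
Reactants: 1 4-methylcatechol
Product: 2 1,2-bis(methoxymethoxy)-4-methylbenzene
Conditions: NaH (2.4 equiv), MOMCl (2.4 equiv), DMF, 0 °C to rt
Reagents that add atoms: chloromethyl methyl ether (MOMCl), COCCl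
Why: Double Williamson-type O-alkylation of the catechol dianion should give the base-stable bis-acetal, which later directs ortho-lithiation and is removable by mild acid at the end.

Step 2
Reactants: 2 1,2-bis(methoxymethoxy)-4-methylbenzene
Product: 4 1-bromo-2,3-bis(methoxymethoxy)-5-methylbenzene, via aryllithium 3 (not isolated)
Conditions: n-BuLi (1.2 equiv), TMEDA, THF, 0 °C; then BrCCl2CCl2Br, −78 °C to rt
Reagents that add atoms: 1,2-dibromo-1,1,2,2-tetrachloroethane, BrC(Cl)(Cl)C(Cl)(Cl)Br
Why: Directed ortho-metalation by the OMOM groups should occur at the one ortho position that is not flanked by the methyl group (the future C8a), and the aryllithium is then quenched by the electrophilic bromine source.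

Step 3
Reactants: 4 1-bromo-2,3-bis(methoxymethoxy)-5-methylbenzene
Product: 5 3-bromo-4-iodo-1,2-bis(methoxymethoxy)-5-methylbenzene
Conditions: NIS (1.05 equiv), TFA (10 mol%), MeCN, 0 °C to rt, dark
Reagents that add atoms: N-iodosuccinimide, O=C1CCC(=O)N1I
Why: Electrophilic aromatic iodination should go to the only free position para to an alkoxy group (the future C4a, para to the C7 OMOM and ortho to the methyl), the other free position being merely ortho to that group.

Step 4
Reactants: 5 3-bromo-4-iodo-1,2-bis(methoxymethoxy)-5-methylbenzene; 6 (S)-(+)-linalool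
Product: 8 (3S)-1-[2-bromo-3,4-bis(methoxymethoxy)-6-methylphenyl]-3,7-dimethyloct-6-en-3-ol, via alkylborane 7 (not isolated)
Conditions: 6 (1.1 equiv), 9-BBN (0.5 M in THF, 1.5 equiv), THF, 0 °C to rt; then 5, Pd(OAc)2 (5 mol%), SPhos (10 mol%), K3PO4 (3 M aq.), THF, 50 °C
Reagents that add atoms: none
Why: Anti-Markovnikov hydroboration by 9-BBN is confined to the monosubstituted vinyl group of 6 (trisubstituted alkene and tertiary hydroxyl tolerated), and the B-alkyl Suzuki–Miyaura coupling should take place at the C–I bond, which undergoes oxidative addition far faster than the doubly flanked C–Br bond, while the carbinol stereocentre (future C2) is carried over from (S)-linalool because no bond to it is made or broken.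

Step 5
Reactants: 8 (3S)-1-[2-bromo-3,4-bis(methoxymethoxy)-6-methylphenyl]-3,7-dimethyloct-6-en-3-ol
Product: 9 (2S)-7,8-bis(methoxymethoxy)-2,5-dimethyl-2-(4-methylpent-3-en-1-yl)-3,4-dihydro-2H-chromene
Conditions: Pd(OAc)2 (5 mol%), 2-(di-tert-butylphosphino)-1,1'-binaphthyl (6 mol%), Cs2CO3 (1.5 equiv), toluene, 80 °C
Reagents that add atoms: none
Why: Palladium-catalysed intramolecular C–O cross-coupling (Buchwald–Hartwig etherification) should close ring B by aryl–oxygen reductive elimination, the tertiary alkoxide having no hydrogen on the carbinol carbon to divert the intermediate by β-hydride elimination, and C2 keeps its S configuration because only the O–H and C–Br bonds are broken.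

Step 6
Reactants: 9 (2S)-7,8-bis(methoxymethoxy)-2,5-dimethyl-2-(4-methylpent-3-en-1-yl)-3,4-dihydro-2H-chromene
Product: 11 (2E)-5-[(2S)-7,8-bis(methoxymethoxy)-2,5-dimethyl-3,4-dihydro-2H-chromen-2-yl]-2-methylpent-2-enal, via allylic alcohol 10 (not isolated)
Conditions: SeO2 (0.3 equiv), t-BuOOH (3 equiv), salicylic acid (10 mol%), CH2Cl2, rt; filter, then MnO2 (15 equiv), CH2Cl2, rt
Reagents that add atoms: selenium dioxide (oxygen carrier), O=[Se]=O; tert-butyl hydroperoxide (terminal oxygen source), CC(C)(C)OO
Why: SeO2 allylic oxidation (ene reaction followed by [2,3]-sigmatropic shift) is selective for the (E)-methyl group of a gem-dimethyl trisubstituted alkene, and MnO2 then oxidises the allylic alcohol 10, together with any aldehyde already formed, to the single (E)-enal.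

Step 7
Reactants: 11 (2E)-5-[(2S)-7,8-bis(methoxymethoxy)-2,5-dimethyl-3,4-dihydro-2H-chromen-2-yl]-2-methylpent-2-enal
Product: 12 (2S)-7,8-bis(methoxymethoxy)-2,5-dimethyl-2-[(3E)-4-methylhexa-3,5-dien-1-yl]-3,4-dihydro-2H-chromene
Conditions: Ph3PCH3Br (1.5 equiv), KN(SiMe3)2 (1.4 equiv), THF, 0 °C; then 11, −78 °C to rt
Reagents that add atoms: methyltriphenylphosphonium bromide, C[P+](c1ccccc1)(c1ccccc1)c1ccccc1.[Br-]
Why: Wittig methylenation of the aldehyde with the non-stabilised ylide should give the terminal vinyl group without touching the geometry of the trisubstituted C3'=C4' alkene.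

Step 8
Reactants: 13 6-methylhept-5-en-2-one
Product: 15 6-methylhept-5-en-1-yne, via enol phosphate 14 (not isolated)
Conditions: LiN(i-Pr)2 (1.05 equiv), THF, −78 °C; ClP(O)(OEt)2, −78 °C to rt; then LiN(i-Pr)2 (2.3 equiv), THF, −78 °C to rt
Reagents that add atoms: none
Why: Kinetic deprotonation on the methyl side gives the terminal enolate, whose O-phosphorylation and base-induced elimination of diethyl phosphate (enol phosphate route to alkynes) should deliver the terminal alkyne, held as the acetylide until work-up.

Step 9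
Reactants: 15 6-methylhept-5-en-1-yne
Product: 17 (1E)-1-iodo-2,6-dimethylhepta-1,5-diene, via alkenylalane 16 (not isolated)
Conditions: AlMe3 (2 equiv), Cp2ZrCl2 (20 mol%), CH2Cl2, 0 °C to rt; then I2, THF, −30 °C to 0 °C
Reagents that add atoms: trimethylaluminium, C[Al](C)C; iodine, II
Why: Zirconium-catalysed carboalumination (Negishi) adds CH3 and Al syn across the alkyne with methyl on the internal carbon, and iodinolysis of the C–Al bond with retention should give the (E)-alkenyl iodide.

Step 10
Reactants: 12 (2S)-7,8-bis(methoxymethoxy)-2,5-dimethyl-2-[(3E)-4-methylhexa-3,5-dien-1-yl]-3,4-dihydro-2H-chromene; 17 (1E)-1-iodo-2,6-dimethylhepta-1,5-diene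
Product: 19 (2S)-7,8-bis(methoxymethoxy)-2,5-dimethyl-2-[(3E,7E)-4,8,12-trimethyltrideca-3,7,11-trien-1-yl]-3,4-dihydro-2H-chromene, via homoallylborane 18 (not isolated)
Conditions: 12, 9-BBN (0.5 M in THF, 1.3 equiv), THF, 0 °C to rt; then 17 (1.3 equiv), Pd(dppf)Cl2 (5 mol%), AsPh3 (10 mol%), Cs2CO3 (3 equiv), DMF/H2O, rt
Reagents that add atoms: none
Why: 9-BBN adds syn and anti-Markovnikov to the monosubstituted C5'=C6' end of the diene with boron going to C6', so that 18 is a homoallylborane in which the (E)-C3'=C4' alkene is untouched; oxidative addition of zerovalent palladium to the C–I bond of 17, base-assisted transfer of the primary alkyl group from boron to palladium and reductive elimination then form the C6'–C7' bond. The closest known reaction type is the B-alkyl Suzuki–Miyaura coupling of 9-BBN-derived alkylboranes with (E)-alkenyl iodides, including boranes made by monohydroboration of 2-substituted 1,3-dienes, as used to assemble head-to-tail 1,5-dienes of terpenoids. No ring is closed and no stereocentre is created, and C2 is remote and unaffected. The step needs regioselective hydroboration, secured by the steric demand of 9-BBN, which takes the terminal CH2 of the vinyl group and leaves trisubstituted alkenes and MOM acetals alone; it needs retention of both alkene geometries, secured because oxidative addition and reductive elimination at the sp2 carbon are stereoretentive and C3'=C4' never takes part; and it needs reductive elimination to outrun β-hydride elimination of the alkylpalladium, for which the wide-bite-angle dppf ligand with AsPh3 is chosen.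

Step 11
Reactants: 19 (2S)-7,8-bis(methoxymethoxy)-2,5-dimethyl-2-[(3E,7E)-4,8,12-trimethyltrideca-3,7,11-trien-1-yl]-3,4-dihydro-2H-chromene
Product: 20 (2S)-2,5-dimethyl-2-[(3E,7E)-4,8,12-trimethyltrideca-3,7,11-trien-1-yl]-3,4-dihydro-2H-chromene-7,8-diol
Conditions: HCl (3 M in MeOH), THF, degassed, 0 °C to rt, argon
Reagents that add atoms: none
Why: Acid-catalysed methanolysis of the two aryl MOM acetals (transacetalisation to dimethoxymethane) should free the catechol under conditions mild enough for the isolated trisubstituted alkenes and the tertiary aryl ether at C2, air being excluded to protect the electron-rich catechol.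

Compound list
1 | 4-methylcatechol (4-methylbenzene-1,2-diol) | Cc1ccc(O)c(O)c1 | starting material
2 | 1,2-bis(methoxymethoxy)-4-methylbenzene | COCOc1ccc(C)cc1OCOC | intermediate
3 | [2,3-bis(methoxymethoxy)-5-methylphenyl]lithium | [Li]c1cc(C)cc(OCOC)c1OCOC | intermediate (not isolated)
4 | 1-bromo-2,3-bis(methoxymethoxy)-5-methylbenzene | COCOc1cc(C)cc(Br)c1OCOC | intermediate
5 | 3-bromo-4-iodo-1,2-bis(methoxymethoxy)-5-methylbenzene | COCOc1cc(C)c(I)c(Br)c1OCOC | intermediate
6 | (S)-(+)-linalool, (3S)-3,7-dimethylocta-1,6-dien-3-ol | CC(C)=CCC[C@@](O)(C)C=C | starting material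
7 | 9-[(3R)-3-hydroxy-3,7-dimethyloct-6-en-1-yl]-9-borabicyclo[3.3.1]nonane (same spatial arrangement as 6; the descriptor changes because boron ranks below carbon) | CC(C)=CCC[C@@](O)(C)CCB1C2CCCC1CCC2 | intermediate (not isolated)
8 | (3S)-1-[2-bromo-3,4-bis(methoxymethoxy)-6-methylphenyl]-3,7-dimethyloct-6-en-3-ol | CC(C)=CCC[C@@](O)(C)CCc1c(C)cc(OCOC)c(OCOC)c1Br | intermediate
9 | (2S)-7,8-bis(methoxymethoxy)-2,5-dimethyl-2-(4-methylpent-3-en-1-yl)-3,4-dihydro-2H-chromene | CC(C)=CCC[C@@]1(C)CCc2c(C)cc(OCOC)c(OCOC)c2O1 | intermediate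
10 | (2E)-5-[(2S)-7,8-bis(methoxymethoxy)-2,5-dimethyl-3,4-dihydro-2H-chromen-2-yl]-2-methylpent-2-en-1-ol | OC/C(C)=C/CC[C@@]1(C)CCc2c(C)cc(OCOC)c(OCOC)c2O1 | intermediate (not isolated)
11 | (2E)-5-[(2S)-7,8-bis(methoxymethoxy)-2,5-dimethyl-3,4-dihydro-2H-chromen-2-yl]-2-methylpent-2-enal | O=C/C(C)=C/CC[C@@]1(C)CCc2c(C)cc(OCOC)c(OCOC)c2O1 | intermediate
12 | (2S)-7,8-bis(methoxymethoxy)-2,5-dimethyl-2-[(3E)-4-methylhexa-3,5-dien-1-yl]-3,4-dihydro-2H-chromene | C=C/C(C)=C/CC[C@@]1(C)CCc2c(C)cc(OCOC)c(OCOC)c2O1 | intermediate
13 | 6-methylhept-5-en-2-one | CC(=O)CCC=C(C)C | starting material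
14 | diethyl 6-methylhepta-1,5-dien-2-yl phosphate | C=C(CCC=C(C)C)OP(=O)(OCC)OCC | intermediate (not isolated)
15 | 6-methylhept-5-en-1-yne | C#CCCC=C(C)C | intermediate
16 | [(1E)-2,6-dimethylhepta-1,5-dien-1-yl]dimethylalane | C[Al](C)/C=C(\C)CCC=C(C)C | intermediate (not isolated)
17 | (1E)-1-iodo-2,6-dimethylhepta-1,5-diene | I/C=C(\C)CCC=C(C)C | intermediate
18 | 9-{(3E)-6-[(2S)-7,8-bis(methoxymethoxy)-2,5-dimethyl-3,4-dihydro-2H-chromen-2-yl]-3-methylhex-3-en-1-yl}-9-borabicyclo[3.3.1]nonane | B1(CC/C(C)=C/CC[C@@]3(C)CCc4c(C)cc(OCOC)c(OCOC)c4O3)C2CCCC1CCC2 | intermediate (not isolated)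
19 | (2S)-7,8-bis(methoxymethoxy)-2,5-dimethyl-2-[(3E,7E)-4,8,12-trimethyltrideca-3,7,11-trien-1-yl]-3,4-dihydro-2H-chromene | CC(C)=CCC/C(C)=C/CC/C(C)=C/CC[C@@]1(C)CCc2c(C)cc(OCOC)c(OCOC)c2O1 | intermediate
20 | (2S)-2,5-dimethyl-2-[(3E,7E)-4,8,12-trimethyltrideca-3,7,11-trien-1-yl]-3,4-dihydro-2H-chromene-7,8-diol | CC(C)=CCC/C(C)=C/CC/C(C)=C/CC[C@@]1(C)CCc2c(C)cc(O)c(O)c2O1 | target

Total step count: 11 steps. Longest linear sequence: 9 steps (steps 1 to 7, then 10 and 11, from 4-methylcatechol); steps 8 and 9 make the alkenyl iodide in a side branch.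

Steps most likely to fail, with fallbacks

Step 5. The C–O reductive elimination from the electron-rich, doubly ortho-substituted arylpalladium alkoxide may be sluggish, so that protodebromination takes over. The ring oxygen would then be taken from a phenol and the C2 stereocentre set by catalysis instead of from linalool. Setting out from 2, bromination with NBS in MeCN para to the C2 OMOM group should give 1-bromo-4,5-bis(methoxymethoxy)-2-methylbenzene F1. Deprotonation between Br and OMOM with LiN(i-Pr)2 at −78 °C, trapping with B(OMe)3 and oxidation with H2O2/NaOH should give 2-bromo-5,6-bis(methoxymethoxy)-3-methylphenol F2. Palladium-catalysed asymmetric allylic etherification (Tsuji–Trost type) of F2 with geranyl methyl carbonate F3 (made from commercial geraniol with methyl chloroformate and pyridine) should give the tertiary aryl ether 4-bromo-3-{[(3S)-3,7-dimethylocta-1,6-dien-3-yl]oxy}-1,2-bis(methoxymethoxy)-5-methylbenzene F4. The conditions would be Pd2(dba)3 and N,N'-bis(2-diphenylphosphinobenzoyl)-1,2-diaminocyclohexane in CH2Cl2 at rt, with the ligand enantiomer that the usual model assigns to the S ether. Hydroboration of the vinyl group of F4 with 9-BBN and intramolecular B-alkyl Suzuki–Miyaura coupling at the C–Br bond (Pd(dppf)Cl2, Cs2CO3, DMF/H2O) would close ring B and return to the route at 9.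

Step 10. Regiocontrol in the hydroboration of the conjugated diene may be incomplete, or slow alkyl transfer from boron to palladium may let protodeboronation and β-hydride elimination compete. The C6' nucleophile would then be made stepwise and coupled as an organozinc. Setting out from 12, hydroboration with 9-BBN and oxidative work-up (NaOH, H2O2) should give (3E)-6-[(2S)-7,8-bis(methoxymethoxy)-2,5-dimethyl-3,4-dihydro-2H-chromen-2-yl]-3-methylhex-3-en-1-ol F5, which can be freed of regioisomers at this stage. An Appel-type iodination (PPh3, I2, imidazole) should give (2S)-2-[(3E)-6-iodo-4-methylhex-3-en-1-yl]-7,8-bis(methoxymethoxy)-2,5-dimethyl-3,4-dihydro-2H-chromene F6. Iodine–lithium exchange (t-BuLi, Et2O, −78 °C) and ZnCl2 should give {(3E)-6-[(2S)-7,8-bis(methoxymethoxy)-2,5-dimethyl-3,4-dihydro-2H-chromen-2-yl]-3-methylhex-3-en-1-yl}zinc chloride F7. Negishi coupling of F7 with 17 (Pd(PPh3)4, THF, rt) would form the same C6'–C7' bond and return to the route at 19.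

Step 3. Regiocontrol in the electrophilic iodination may be lost (attack ortho instead of para to the C7 OMOM group), or the acid additive may cause loss of a MOM group. The order of halogenation would then be reversed so that each position is fixed by an unambiguous directing effect. Setting out from 2, NIS in MeCN should iodinate para to the C2 OMOM group to give 1-iodo-4,5-bis(methoxymethoxy)-2-methylbenzene F8. LiN(i-Pr)2 at −78 °C should remove the proton flanked by iodine and OMOM, and quenching with BrCCl2CCl2Br would return to the route at 5.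

Further compounds
F1 | step 5 | 1-bromo-4,5-bis(methoxymethoxy)-2-methylbenzene | COCOc1cc(C)c(Br)cc1OCOC
F2 | step 5 | 2-bromo-5,6-bis(methoxymethoxy)-3-methylphenol | COCOc1cc(C)c(Br)c(O)c1OCOC
F3 | step 5 | geranyl methyl carbonate, (2E)-3,7-dimethylocta-2,6-dien-1-yl methyl carbonate | COC(=O)OC/C=C(\C)CCC=C(C)C
F4 | step 5 | 4-bromo-3-{[(3S)-3,7-dimethylocta-1,6-dien-3-yl]oxy}-1,2-bis(methoxymethoxy)-5-methylbenzene | CC(C)=CCC[C@@](C)(C=C)Oc1c(Br)c(C)cc(OCOC)c1OCOC
F5 | step 10 | (3E)-6-[(2S)-7,8-bis(methoxymethoxy)-2,5-dimethyl-3,4-dihydro-2H-chromen-2-yl]-3-methylhex-3-en-1-ol | OCC/C(C)=C/CC[C@@]1(C)CCc2c(C)cc(OCOC)c(OCOC)c2O1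
F6 | step 10 | (2S)-2-[(3E)-6-iodo-4-methylhex-3-en-1-yl]-7,8-bis(methoxymethoxy)-2,5-dimethyl-3,4-dihydro-2H-chromene | ICC/C(C)=C/CC[C@@]1(C)CCc2c(C)cc(OCOC)c(OCOC)c2O1
F7 | step 10 | {(3E)-6-[(2S)-7,8-bis(methoxymethoxy)-2,5-dimethyl-3,4-dihydro-2H-chromen-2-yl]-3-methylhex-3-en-1-yl}zinc chloride | Cl[Zn]CC/C(C)=C/CC[C@@]1(C)CCc2c(C)cc(OCOC)c(OCOC)c2O1
F8 | step 3 | 1-iodo-4,5-bis(methoxymethoxy)-2-methylbenzene | COCOc1cc(C)c(I)cc1OCOC
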